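## Plan

1. Retrosynthesis: the two aryl gallate esters at O7 and O3' are cut first, then the O1–C2 bond of ring C, which leads back to a trans epoxide across C2–C3, and last the C2–C3 bond itself.
2. Enabling feature: C2 and C3 are neighbouring oxygen-bearing carbons; C2 sits directly on ring B and C3 is separated from ring A only by C4. C2–C3 can therefore be made between a ring B benzylidene (carbene equivalent) and the carbonyl carbon of a ring A arylacetaldehyde, whose oxygen becomes O3.
3. Forward: a ring A arylacetaldehyde (O7 allyl, O5 benzyl, O1 silyl) and a ring B tosylhydrazone salt (O3' allyl, O4' benzyl) are joined as the oxirane. After desilylation O1 closes ring C. O3 is then benzylated, the two allyl ethers are exchanged for tribenzylgalloyl esters, and hydrogenolysis frees every hydroxyl.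
4. Stereochemistry: a chiral sulfide catalyst sets both centres of the (2S,3S)-trans-epoxide. The 6-endo opening inverts C2 and leaves C3, giving (2R,3S). No later step touches C2 or C3.

Key step: step 9

Assumption: the camphor-derived chiral sulfide of step 9 is accessible in both enantiomeric series (from either antipode of 10-camphorsulfonic acid), and the series that delivers (S,S)-trans-epoxides is used.
Assumption: species bound to the rhodium or sulfide catalyst in step 9 (carbene, ylide, betaine) are turnover states of the catalysts, so only the free diazo compound is numbered.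

## Route

Step 1
Reactants: 1 2,4,6-trihydroxybenzaldehyde
Product: 2 4-(allyloxy)-2,6-dihydroxybenzaldehyde
Conditions: allyl bromide (1.0 equiv), NaHCO3 (1.2 equiv), DMF, 40 °C
Reagents that add atoms: allyl bromide, C=CCBr
Why: Williamson ether synthesis: the 4-OH, para to the formyl group and the only phenol not flanking or hydrogen-bonded to the carbonyl, is the most acidic and accessible site, so bicarbonate and one equivalent of allyl bromide should etherify it first.

Step 2
Reactants: 2 4-(allyloxy)-2,6-dihydroxybenzaldehyde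
Product: 3 4-(allyloxy)-2-(benzyloxy)-6-hydroxybenzaldehyde
Conditions: BnBr (1.05 equiv), K2CO3 (1.1 equiv), DMF, 25 °C
Reagents that add atoms: benzyl bromide, BrCc1ccccc1
Why: Williamson ether synthesis: the two remaining phenols are equivalent, and once one is benzylated the other is held in a strong hydrogen bond to the aldehyde, which should stop the alkylation at the monobenzyl ether.

Step 3
Reactants: 3 4-(allyloxy)-2-(benzyloxy)-6-hydroxybenzaldehyde
Product: 4 4-(allyloxy)-2-(benzyloxy)-6-(tert-butyldimethylsilyloxy)benzaldehyde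
Conditions: TBSCl (1.5 equiv), imidazole (3 equiv), DMF, 25 °C
Reagents that add atoms: tert-butyldimethylsilyl chloride, CC(C)(C)[Si](C)(C)Cl
Why: Imidazole-promoted silylation of the chelated phenol masks the future O1 as a silyl ether that survives ylides and dilute acid and is later removed by fluoride without touching allyl or benzyl ethers.

Step 4
Reactants: 4 4-(allyloxy)-2-(benzyloxy)-6-(tert-butyldimethylsilyloxy)benzaldehyde
Product: 5 tert-butyl{5-(allyloxy)-3-(benzyloxy)-2-(2-methoxyethenyl)phenoxy}dimethylsilane (E/Z mixture)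
Conditions: Ph3P(CH2OMe)Cl (1.5 equiv), KN(SiMe3)2 (1.4 equiv), THF, 0 °C; then 4, 0 → 25 °C
Reagents that add atoms: (methoxymethyl)triphenylphosphonium chloride, [Cl-].COC[P+](c1ccccc1)(c1ccccc1)c1ccccc1
Why: Wittig olefination with the methoxymethylene ylide, preformed so that no free base meets the aryl silyl ether, adds the carbon that becomes C3 as an enol ether.

Step 5
Reactants: 5 tert-butyl{5-(allyloxy)-3-(benzyloxy)-2-(2-methoxyethenyl)phenoxy}dimethylsilane
Product: 6 2-[4-(allyloxy)-2-(benzyloxy)-6-(tert-butyldimethylsilyloxy)phenyl]acetaldehyde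
Conditions: 1 M aq. HCl, THF, 25 °C; used directly
Reagents that add atoms: water, O
Why: Acid-catalysed enol ether hydrolysis (C-protonation, hydration of the oxocarbenium ion, loss of methanol) should release the arylacetaldehyde while the aryl silyl, allyl and benzyl ethers tolerate dilute aqueous acid; the aldehyde is taken on at once because it is prone to self-aldol reaction.

Step 6
Reactants: 7 4-(benzyloxy)-3-hydroxybenzaldehyde
Product: 8 3-(allyloxy)-4-(benzyloxy)benzaldehyde
Conditions: allyl bromide (1.2 equiv), K2CO3, DMF, 25 °C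
Reagents that add atoms: allyl bromide, C=CCBr
Why: Williamson ether synthesis on the single free phenol marks O3' with the allyl group that is later exchanged for the gallate.

Step 7
Reactants: 8 3-(allyloxy)-4-(benzyloxy)benzaldehyde
Product: 9 N'-[(E)-3-(allyloxy)-4-(benzyloxy)benzylidene]-4-methylbenzenesulfonohydrazide
Conditions: TsNHNH2 (1.0 equiv), MeOH, 25 °C
Reagents that add atoms: p-toluenesulfonyl hydrazide, Cc1ccc(cc1)S(=O)(=O)NN
Why: Condensation of the aromatic aldehyde with the sulfonyl hydrazide gives the crystalline (E)-tosylhydrazone, the Bamford–Stevens precursor of the ring B carbene equivalent.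

Step 8
Reactants: 9 N'-[(E)-3-(allyloxy)-4-(benzyloxy)benzylidene]-4-methylbenzenesulfonohydrazide
Product: 10 sodium salt of 3-(allyloxy)-4-(benzyloxy)benzaldehyde (E)-tosylhydrazone
Conditions: NaOMe (1.0 equiv), MeOH, 25 °C; evaporate, dry in vacuo, keep dark
Reagents that add atoms: sodium methoxide, [Na+].[O-]C
Why: Acid–base reaction: methoxide removes the sulfonamide N–H completely, and evaporation leaves the dry sodium salt that fragments to the diazo compound on mild warming.

Step 9
Reactants: 6 2-[4-(allyloxy)-2-(benzyloxy)-6-(tert-butyldimethylsilyloxy)phenyl]acetaldehyde; 10 sodium salt of 3-(allyloxy)-4-(benzyloxy)benzaldehyde (E)-tosylhydrazone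
Product: 12 (2S,3S)-2-[3-(allyloxy)-4-(benzyloxy)phenyl]-3-[4-(allyloxy)-2-(benzyloxy)-6-(tert-butyldimethylsilyloxy)benzyl]oxirane, via aryldiazomethane 11 (not isolated)
Conditions: 6 (1.0 equiv), 10 (1.5 equiv), Rh2(OAc)4 (1 mol %), camphor-derived chiral 2-thiabicyclo[2.2.1]heptane sulfide (20 mol %), BnEt3NCl (10 mol %), MeCN, 40 °C; Et3N-deactivated SiO2
Reagents that add atoms: none
Why: Mild thermolysis of salt 10 under phase-transfer catalysis releases diazo compound 11 slowly, Rh2(OAc)4 converts it into a rhodium carbene that the chiral sulfide captures, and the resulting sulfonium ylide adds to the carbonyl carbon of 6 to give a betaine whose alkoxide displaces the sulfide from the former ylide carbon. The closest known reaction type is the sulfide and Rh2(OAc)4 catalysed asymmetric epoxidation of aldehydes with aryldiazomethanes generated in the flask from tosylhydrazone salts (a catalytic Corey–Chaykovsky reaction), which is established for aliphatic as well as aromatic aldehydes. The oxirane closes by a 3-exo-tet displacement that regenerates the sulfide. C2 (the ylide carbon) is controlled by the chiral sulfide, which fixes the ylide conformation and shields one face; C3 is set relative to C2 because the syn betaine reverts to ylide and aldehyde while the anti betaine closes, which should lead to the trans (2S,3S) epoxide. The step needs trans selectivity, face selectivity and chemoselectivity for carbonyl addition over enolisation of 6 and over carbene attack on the allyl ethers: the aryl group of ring B stabilises the ylide enough for betaine formation to be reversible, the silyl ether on O1 removes the only acidic O–H, the low stationary concentration of 11 and the much higher affinity of the carbene for sulfur than for an unactivated terminal alkene protect the allyl groups, and the near-neutral medium limits enolisation.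

Step 10
Reactants: 12 (2S,3S)-2-[3-(allyloxy)-4-(benzyloxy)phenyl]-3-[4-(allyloxy)-2-(benzyloxy)-6-(tert-butyldimethylsilyloxy)benzyl]oxirane
Product: 14 (2R,3S)-7-(allyloxy)-2-[3-(allyloxy)-4-(benzyloxy)phenyl]-5-(benzyloxy)chroman-3-ol, via phenol epoxide 13 (not isolated)
Conditions: TBAF (1.1 equiv), AcOH (1.5 equiv), THF, 0 °C; aq. wash; then CSA (10 mol %), CH2Cl2, −20 → 0 °C
Reagents that add atoms: none
Why: Fluoride desilylation buffered by acetic acid gives the neutral phenol, and Brønsted-acid activation of the epoxide then lets O1 attack the benzylic carbon, activated by the para-benzyloxy group of ring B, in a 6-endo-tet epoxide opening with inversion at C2 and no change at C3, which should give the 2,3-trans flavan-3-ol.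

Step 11
Reactants: 14 (2R,3S)-7-(allyloxy)-2-[3-(allyloxy)-4-(benzyloxy)phenyl]-5-(benzyloxy)chroman-3-ol
Product: 15 (2R,3S)-7-(allyloxy)-2-[3-(allyloxy)-4-(benzyloxy)phenyl]-3,5-bis(benzyloxy)chromane
Conditions: NaH (1.3 equiv), BnBr (1.3 equiv), Bu4NI (cat.), DMF, 0 → 25 °C
Reagents that add atoms: benzyl bromide, BrCc1ccccc1
Why: Williamson ether synthesis on the sodium alkoxide of the only free hydroxyl caps O3, so that the next two steps address O7 and O3' alone; C2–H and C3–H are not acidic and keep their configuration.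

Step 12
Reactants: 15 (2R,3S)-7-(allyloxy)-2-[3-(allyloxy)-4-(benzyloxy)phenyl]-3,5-bis(benzyloxy)chromane
Product: 16 (2R,3S)-3,5-bis(benzyloxy)-2-[4-(benzyloxy)-3-hydroxyphenyl]chroman-7-ol
Conditions: Pd(PPh3)4 (5 mol %), morpholine (10 equiv), THF, 25 °C
Reagents that add atoms: none
Why: Tsuji–Trost-type deallylation: zerovalent palladium ionises the two aryl allyl ethers to π-allyl complexes that morpholine intercepts, while benzyl ethers and the chroman stay inert.

Step 13
Reactants: 16 (2R,3S)-3,5-bis(benzyloxy)-2-[4-(benzyloxy)-3-hydroxyphenyl]chroman-7-ol; 17 3,4,5-tris(benzyloxy)benzoic acid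
Product: 18 (2R,3S)-3,5-bis(benzyloxy)-2-{4-(benzyloxy)-3-[3,4,5-tris(benzyloxy)benzoyloxy]phenyl}chroman-7-yl 3,4,5-tris(benzyloxy)benzoate
Conditions: 17 (2.4 equiv), DCC (2.6 equiv), DMAP (0.3 equiv), CH2Cl2, 0 → 25 °C
Reagents that add atoms: none
Why: Steglich esterification: the carbodiimide-activated acid is passed by DMAP to the two phenols, the only nucleophiles left in the molecule.

Step 14
Reactants: 18 (2R,3S)-3,5-bis(benzyloxy)-2-{4-(benzyloxy)-3-[3,4,5-tris(benzyloxy)benzoyloxy]phenyl}chroman-7-yl 3,4,5-tris(benzyloxy)benzoate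
Product: 19 catechin 7,3'-di-O-gallate, (2R,3S)-3,5-dihydroxy-2-[4-hydroxy-3-(3,4,5-trihydroxybenzoyloxy)phenyl]chroman-7-yl 3,4,5-trihydroxybenzoate
Conditions: H2 (1 atm), Pd(OH)2/C, THF/MeOH, 25 °C
Reagents that add atoms: none
Why: Heterogeneous hydrogenolysis cleaves all nine O-benzyl groups (four on the flavan, six on the galloyl units minus none shared) under neutral conditions that leave the aryl esters, the C2–O1 bond and both stereocentres untouched and offer no base to promote acyl migration between O3' and O4'.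

## Compound list

1 | 2,4,6-trihydroxybenzaldehyde | O=Cc1c(O)cc(O)cc1O | starting material
2 | 4-(allyloxy)-2,6-dihydroxybenzaldehyde | O=Cc1c(O)cc(OCC=C)cc1O | intermediate
3 | 4-(allyloxy)-2-(benzyloxy)-6-hydroxybenzaldehyde | O=Cc1c(O)cc(OCC=C)cc1OCc1ccccc1 | intermediate
4 | 4-(allyloxy)-2-(benzyloxy)-6-(tert-butyldimethylsilyloxy)benzaldehyde | O=Cc1c(O[Si](C)(C)C(C)(C)C)cc(OCC=C)cc1OCc1ccccc1 | intermediate
5 | tert-butyl{5-(allyloxy)-3-(benzyloxy)-2-(2-methoxyethenyl)phenoxy}dimethylsilane (E/Z mixture) | COC=Cc1c(O[Si](C)(C)C(C)(C)C)cc(OCC=C)cc1OCc1ccccc1 | intermediate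
6 | 2-[4-(allyloxy)-2-(benzyloxy)-6-(tert-butyldimethylsilyloxy)phenyl]acetaldehyde | O=CCc1c(O[Si](C)(C)C(C)(C)C)cc(OCC=C)cc1OCc1ccccc1 | intermediate
7 | 4-(benzyloxy)-3-hydroxybenzaldehyde | O=Cc1ccc(OCc2ccccc2)c(O)c1 | starting material
8 | 3-(allyloxy)-4-(benzyloxy)benzaldehyde | O=Cc1ccc(OCc2ccccc2)c(OCC=C)c1 | intermediate
9 | N'-[(E)-3-(allyloxy)-4-(benzyloxy)benzylidene]-4-methylbenzenesulfonohydrazide | Cc1ccc(S(=O)(=O)N/N=C/c2ccc(OCc3ccccc3)c(OCC=C)c2)cc1 | intermediate
10 | sodium salt of 3-(allyloxy)-4-(benzyloxy)benzaldehyde (E)-tosylhydrazone | [Na+].Cc1ccc(S(=O)(=O)[N-]/N=C/c2ccc(OCc3ccccc3)c(OCC=C)c2)cc1 | intermediate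
11 | 2-(allyloxy)-1-(benzyloxy)-4-(diazomethyl)benzene (formed in the flask) | [N-]=[N+]=Cc1ccc(OCc2ccccc2)c(OCC=C)c1 | intermediate
12 | (2S,3S)-2-[3-(allyloxy)-4-(benzyloxy)phenyl]-3-[4-(allyloxy)-2-(benzyloxy)-6-(tert-butyldimethylsilyloxy)benzyl]oxirane | C=CCOc1cc(OCc2ccccc2)c(C[C@@H]2O[C@H]2c2ccc(OCc3ccccc3)c(OCC=C)c2)c(O[Si](C)(C)C(C)(C)C)c1 | intermediate
13 | 5-(allyloxy)-2-{[(2S,3S)-3-(3-(allyloxy)-4-(benzyloxy)phenyl)oxiran-2-yl]methyl}-3-(benzyloxy)phenol (formed in the flask) | C=CCOc1cc(OCc2ccccc2)c(C[C@@H]2O[C@H]2c2ccc(OCc3ccccc3)c(OCC=C)c2)c(O)c1 | intermediate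
14 | (2R,3S)-7-(allyloxy)-2-[3-(allyloxy)-4-(benzyloxy)phenyl]-5-(benzyloxy)chroman-3-ol | C=CCOc1cc(OCc2ccccc2)c2c(c1)O[C@H](c1ccc(OCc3ccccc3)c(OCC=C)c1)[C@@H](O)C2 | intermediate
15 | (2R,3S)-7-(allyloxy)-2-[3-(allyloxy)-4-(benzyloxy)phenyl]-3,5-bis(benzyloxy)chromane | C=CCOc1cc(OCc2ccccc2)c2c(c1)O[C@H](c1ccc(OCc3ccccc3)c(OCC=C)c1)[C@@H](OCc1ccccc1)C2 | intermediate
16 | (2R,3S)-3,5-bis(benzyloxy)-2-[4-(benzyloxy)-3-hydroxyphenyl]chroman-7-ol | Oc1cc(OCc2ccccc2)c2c(c1)O[C@H](c1ccc(OCc3ccccc3)c(O)c1)[C@@H](OCc1ccccc1)C2 | intermediate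
17 | 3,4,5-tris(benzyloxy)benzoic acid | OC(=O)c1cc(OCc2ccccc2)c(OCc2ccccc2)c(OCc2ccccc2)c1 | starting material
18 | (2R,3S)-3,5-bis(benzyloxy)-2-{4-(benzyloxy)-3-[3,4,5-tris(benzyloxy)benzoyloxy]phenyl}chroman-7-yl 3,4,5-tris(benzyloxy)benzoate | O=C(Oc1cc(OCc2ccccc2)c2c(c1)O[C@H](c1ccc(OCc3ccccc3)c(OC(=O)c3cc(OCc4ccccc4)c(OCc4ccccc4)c(OCc4ccccc4)c3)c1)[C@@H](OCc1ccccc1)C2)c1cc(OCc2ccccc2)c(OCc2ccccc2)c(OCc2ccccc2)c1 | intermediate
19 | catechin 7,3'-di-O-gallate, (2R,3S) | O=C(Oc1cc(O)c2c(c1)O[C@H](c1ccc(O)c(OC(=O)c3cc(O)c(O)c(O)c3)c1)[C@@H](O)C2)c1cc(O)c(O)c(O)c1 | target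

## Count and risks

Total steps: 14. Longest linear sequence: 11 steps (steps 1–5 and 9–14, from 1 to 19).

**Step 9 (key epoxidation).** Three things may go wrong:
- proton transfer from the α-CH2 of the aldehyde to the ylide, which leads to self-condensation;
- less reversible betaine formation, because the ylide is electron-rich and the aldehyde aliphatic, which erodes trans and face selectivity;
- acid-induced opening of the sensitive epoxide during isolation.

The fallback sets out from 6 (with 8 as partner) and returns at 12, taking its stereochemistry from a chiral dioxirane and not from a sulfide. Aldehyde 6 is reduced (NaBH4, MeOH, 0 °C) to 2-[4-(allyloxy)-2-(benzyloxy)-6-(tert-butyldimethylsilyloxy)phenyl]ethanol F1. A Mitsunobu reaction with 1-phenyl-1H-tetrazole-5-thiol (PPh3, DIAD, THF) gives the thioether 5-({2-[4-(allyloxy)-2-(benzyloxy)-6-(tert-butyldimethylsilyloxy)phenyl]ethyl}sulfanyl)-1-phenyl-1H-tetrazole F2. Oxidation with H2O2 and catalytic (NH4)6Mo7O24 in EtOH gives the sulfone 5-({2-[4-(allyloxy)-2-(benzyloxy)-6-(tert-butyldimethylsilyloxy)phenyl]ethyl}sulfonyl)-1-phenyl-1H-tetrazole F3. Julia–Kocienski olefination of F3 with the non-enolisable aldehyde 8 (KN(SiMe3)2, 1,2-dimethoxyethane, −60 °C) should give tert-butyl{5-(allyloxy)-2-[(E)-3-(3-(allyloxy)-4-(benzyloxy)phenyl)prop-2-enyl]-3-(benzyloxy)phenoxy}dimethylsilane F4. Shi epoxidation of F4 then gives 12. It uses the enantiomer of the D-fructose-derived ketone (the D-ketone gives (R,R)-epoxides from trans-β-alkylstyrenes), with KHSO5 (as 2KHSO5·KHSO4·K2SO4) and K2CO3 in MeCN/dimethoxymethane/water at 0 °C. The terminal allyl ethers are poor substrates for the dioxirane.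

**Step 10 (desilylation and ring closure).** Three things may go wrong:
- 5-exo attack of a transient phenoxide on C3 before the acid is present;
- ionisation of the epoxide to a free benzylic cation, with loss of stereochemical fidelity at C2;
- capture of that cation by the electron-rich ring A of a second molecule.

The fallback sets out from 12 and returns at 14. It removes the epoxide before the phenol is freed, so only C2 can act as electrophile. Acid-catalysed hydration of 12 (cat. HClO4, THF/H2O, 0 °C) gives (2S)-3-[4-(allyloxy)-2-(benzyloxy)-6-(tert-butyldimethylsilyloxy)phenyl]-1-[3-(allyloxy)-4-(benzyloxy)phenyl]propane-1,2-diol F5 (C1 epimers are of no consequence). TBAF/AcOH gives (2S)-3-[4-(allyloxy)-2-(benzyloxy)-6-hydroxyphenyl]-1-[3-(allyloxy)-4-(benzyloxy)phenyl]propane-1,2-diol F6. Orthoformate cyclisation (HC(OEt)3, PPTS, 1,2-dichloroethane, 25 → 60 °C) proceeds through the cyclic orthoester and its benzylic cation, which the phenol should trap trans to the C3 oxygen. This gives (2R,3S)-7-(allyloxy)-2-[3-(allyloxy)-4-(benzyloxy)phenyl]-5-(benzyloxy)chroman-3-yl formate F7. Methanolysis (K2CO3, MeOH) gives 14.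

**Step 1 (mono-allylation).** Over-alkylation to the 2,4-diallyl ether and C-allylation of the phloroglucinol ring may consume the material. The fallback sets out from 1 and returns at 3, using only alkylations whose site is fixed by the hydrogen bond to the aldehyde. MOMCl (2.2 equiv) and iPr2NEt in CH2Cl2 at 0 °C leave the chelated phenol and give 2-hydroxy-4,6-bis(methoxymethoxy)benzaldehyde F8. BnBr and K2CO3 in DMF at 60 °C give 2-(benzyloxy)-4,6-bis(methoxymethoxy)benzaldehyde F9. HCl in MeOH removes both acetals and gives 2-(benzyloxy)-4,6-dihydroxybenzaldehyde F10. Allyl bromide (1.0 equiv) and K2CO3 in acetone then etherify only the unchelated 4-OH and give 3.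

## Further compounds

F1 | step 9 | 2-[4-(allyloxy)-2-(benzyloxy)-6-(tert-butyldimethylsilyloxy)phenyl]ethanol | OCCc1c(O[Si](C)(C)C(C)(C)C)cc(OCC=C)cc1OCc1ccccc1
F2 | step 9 | 5-({2-[4-(allyloxy)-2-(benzyloxy)-6-(tert-butyldimethylsilyloxy)phenyl]ethyl}sulfanyl)-1-phenyl-1H-tetrazole | C=CCOc1cc(OCc2ccccc2)c(CCSc2nnnn2-c2ccccc2)c(O[Si](C)(C)C(C)(C)C)c1
F3 | step 9 | 5-({2-[4-(allyloxy)-2-(benzyloxy)-6-(tert-butyldimethylsilyloxy)phenyl]ethyl}sulfonyl)-1-phenyl-1H-tetrazole | C=CCOc1cc(OCc2ccccc2)c(CCS(=O)(=O)c2nnnn2-c2ccccc2)c(O[Si](C)(C)C(C)(C)C)c1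
F4 | step 9 | tert-butyl{5-(allyloxy)-2-[(E)-3-(3-(allyloxy)-4-(benzyloxy)phenyl)prop-2-enyl]-3-(benzyloxy)phenoxy}dimethylsilane | C=CCOc1cc(OCc2ccccc2)c(C/C=C/c2ccc(OCc3ccccc3)c(OCC=C)c2)c(O[Si](C)(C)C(C)(C)C)c1
F5 | step 10 | (2S)-3-[4-(allyloxy)-2-(benzyloxy)-6-(tert-butyldimethylsilyloxy)phenyl]-1-[3-(allyloxy)-4-(benzyloxy)phenyl]propane-1,2-diol (C1 epimers) | C=CCOc1cc(OCc2ccccc2)c(C[C@H](O)C(O)c2ccc(OCc3ccccc3)c(OCC=C)c2)c(O[Si](C)(C)C(C)(C)C)c1
F6 | step 10 | (2S)-3-[4-(allyloxy)-2-(benzyloxy)-6-hydroxyphenyl]-1-[3-(allyloxy)-4-(benzyloxy)phenyl]propane-1,2-diol (C1 epimers) | C=CCOc1cc(OCc2ccccc2)c(C[C@H](O)C(O)c2ccc(OCc3ccccc3)c(OCC=C)c2)c(O)c1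
F7 | step 10 | (2R,3S)-7-(allyloxy)-2-[3-(allyloxy)-4-(benzyloxy)phenyl]-5-(benzyloxy)chroman-3-yl formate | C=CCOc1cc(OCc2ccccc2)c2c(c1)O[C@H](c1ccc(OCc3ccccc3)c(OCC=C)c1)[C@@H](OC=O)C2
F8 | step 1 | 2-hydroxy-4,6-bis(methoxymethoxy)benzaldehyde | O=Cc1c(O)cc(OCOC)cc1OCOC
F9 | step 1 | 2-(benzyloxy)-4,6-bis(methoxymethoxy)benzaldehyde | O=Cc1c(OCc2ccccc2)cc(OCOC)cc1OCOC
F10 | step 1 | 2-(benzyloxy)-4,6-dihydroxybenzaldehyde | O=Cc1c(OCc2ccccc2)cc(O)cc1O
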